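A closed, stirred vessel holds solid substrate, second substrate and reagent, and the question is how much target stands in it at the end.

common to all: solid substrate 0.20 M

| run | reagent | second substrate | remark | time |
|---|---|---|---|---|
| Monday's | 0.10 M | 0.34 M | run made earlier |  |
| Thursday's | 0.10 M | 0.81 M | run made earlier |  |
| Friday's | 0.20 M | 0.40 M | run made earlier |  |
| summer | 0.100 M | 0.400 M |  | 8.0 h |
| autumn | 0.400 M | 1.20 M |  | 8.0 h |

| run | time / h | target / % |
|---|---|---|
| Monday's | 0.333 | 3.4 |
| Monday's | 0.500 | 6.2 |
| Monday's | 0.833 | 8.7 |
| Monday's | 1.33 | 9.7 |
| Monday's | 2.50 | 7.9 |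
| Monday's | 4.00 | 9.0 |
| Thursday's | 0.250 | 1.1 |
| Thursday's | 0.833 | 5.1 |
| Thursday's | 1.33 | 4.1 |
| Thursday's | 2.00 | 4.2 |
| Thursday's | 3.00 | 4.9 |
| Thursday's | 4.00 | 4.2 |
| Friday's | 0.333 | 7.6 |
| Friday's | 1.00 | 16.8 |
| Friday's | 2.00 | 18.5 |
| Friday's | 3.00 | 18.7 |
| Friday's | 4.00 | 17.9 |

(readings scatter by 0.5 percentage points)

- solid, in amounts per volume of the solution: solid substrate
- at the start none of the solid substrate is in solution
- what has only dissolved of solid substrate counts as not reacted
- a reading or a percentage of target counts all its forms, free or not

- the flask that ends with the higher amount of target, in percent of the solid substrate charged, or "neither" when 2 percentage points or less lies between them (summer / autumn / neither)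
- final target, as a percentage of the solid substrate charged, in summer
- final target, as a percentage of the solid substrate charged, in autumn

**Does the time matter?** I think not, since Friday's run reads 18.5% at 2.00 h and 17.9% at 4.00 h, and the other runs also stand level well before 8.0 h. So I take the mean of each level stretch as the target concentration T, which gives 0.0177 M on Monday, 0.00870 M on Thursday and 0.0367 M on Friday.

**What is large and what is small?** Target is the small thing, with Monday's 0.0177 M less than the 0.10 M of reagent charged. I therefore assume that the reagent R not in target went to a loss with second substrate, charged at A, and I correct A for that use. My split constant S is target per reagent lost, times second substrate left, S = T(A − R + T)/(R − T), a ratio of level amounts with the unit of a concentration.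

**Is it constant?** Not cleanly: 0.0556 M, 0.0685 M and 0.0533 M, so I carry the mean 0.0591 M with that spread.

**Your numbers?** Rearranged, T(T + b) = SR with b = A − R + S. Summer has b = 0.359 M and T = 0.0158 M, or 7.88%. Autumn has b = 0.859 M and T = 0.0267 M, or 13.3%.

The forecast names autumn, with 8.6% (7.5% to 9.7%) in summer and 12.5% (10% to 15.5%) in autumn, holding that “it scales about as reagent/second substrate”. My reckoning picks the same flask but stands lower in summer and higher in autumn.

The flask gives autumn, with 7.28% in summer and 16.2% in autumn.

    starting material + reagent ⇌ target (K = 9.70 /M, k = 0.00330 /M/s)
    solid substrate ⇌ starting material, rate k2*(cs2 - [starting material]) while solid is left; crystals form when [starting material] > cs2 (solubility = 0.0630 M, k = 0.00140 /s)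
    second substrate + reagent ⇌ second product (K = 9.40 /M, k = 9.80 × 10⁻⁴ /M/s)
    reagent + target ⇌ idle adduct, settled at all times (K = 9.60 /M)

In summer, the half-life of reagent by the forward rate of its loss to second product alone is 0.58 h at 8.00 h, far shorter than the 8.0 h run, and summer still reads 7.27% at 80.0 h. For the summer flask with 0.025 M of reagent, S gives 1.69% and the flask holds 1.52%. With idle adduct taken out of target, the end states give S = 0.0652 M in summer and 0.0650 M in autumn.

The numbers in the tables stem from a simulated flask on assumed constants.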